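**Remark on the chemistry:** the carbinol carbon made in step 9 is expected as a mixture of epimers and is left undefined in 19–21 because step 12 turns it into an sp2 carbon; enol ether 6 is likewise used as a mixture of double-bond isomers.

## Analysis of the target

The target 22 is a 2,3-dihydro-1-benzofuran. Its benzene ring (ring A: C3a, C4, C5, C6, C7, C7a) has no hydrogen left: hydroxyl on C4 and C6, acetyl on C5, and on C7 a CH2 link to C3 of a 6-ethyl-4-hydroxy-5-methylpyran-2-one (ring C). The dihydrofuran (ring B: O1, C2, C3) is fused across C3a–C7a.

There is one stereocentre, C2 (R), which bears H, O1, C3 and the 6-methylhepta-1,5-dien-2-yl group. Nothing else in the molecule can relay configuration to it, so it has to be bought or set by a reagent.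

C2 is both allylic to the 1,1-disubstituted alkene and bonded to the aryl ether oxygen. The C2–O1 bond can therefore ionise under strong acid or with zerovalent palladium, and C2–H would become acidic if the alkene carbon were ever a carbonyl carbon. The trisubstituted alkene is sensitive to acid and electrophiles, the 4-hydroxypyranone is an acidic, ambident nucleophile with a lactone, and the acetyl group sits between two chelating phenols.

The difficulty is regiochemical as much as stereochemical: on a hexasubstituted ring, O1 must end up next to C7 and C3 next to C4, and C2 must be made without strongly acidic or basic steps afterwards.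

The strategy rests on one feature. C7a carries O1 and lies between C3a, which needs the C3 carbon, and C7, which already carries carbon. An aryl iodide with iodine on C7a, hydrogen on C3a and a blocked C7 is exactly the pattern in which a Catellani-type relay alkylates the ortho carbon and ends at the ipso carbon with a heteroatom. A terminal epoxide holds C3, C2 and O1 in the right order.

## Retrosynthetic reasoning

**22 back to 21.** Only functional groups change. The three acidic hydroxyls are carried as methoxymethyl ethers, and the 1,1-disubstituted alkene is carried as a tertiary carbinol acetal with a trimethylsilylmethyl group on the same carbon. This mask puts no alkene next to the epoxide and no acidic hydrogen on C2, and acid converts it regiospecifically into the exocyclic methylene. An acetal is used on the carbinol instead of a silyl ether because a silyl group could migrate to the alkoxide that appears on the neighbouring carbon in the key step. The forward reaction must ionise the tertiary acetal, lose silicon, and free three hydroxyls without touching C2–O1.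

**21 back to 13 and 20.** The bonds C3a–C3 and C7a–O1 are cut, which removes ring B and divides the molecule into the aryl iodide 13 and the epoxide 20, of similar size. Neither cut bond is at the stereocentre: C2 stays inside the epoxide, and its C–O bond is never broken. Closing the ring from the other side, by displacement at C2, was not considered: C2 is flanked by a fully substituted carbon and would have to be inverted. The forward reaction is a palladium-catalysed relay through a strained bicyclic alkene. It must alkylate C3a with the CH2 end of the epoxide and then join the liberated oxygen to the carbon that held iodine.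

**20 back to 14 and 16.** The side chain is cut at the two carbon–carbon bonds of the carbinol carbon. The acetal 20 comes from alcohol 19; 19 comes from ketone 18 and a (trimethylsilyl)methyl nucleophile; 18 comes from Weinreb amide 15 and the Grignard reagent 17 of bromide 16; and 15 comes from the glycidic ester 14. The stereocentre is bought with 14, and none of these steps touches it.

**13 back to 4 and 9.** The triol 12 is the uncapped form of 13. In 12 the aryl–CH2 bond at the future C7 is cut. The CH2 comes from a one-carbon iminium electrophile that turns pyranone 9 into Mannich base 10 and, by loss of the amine, into methide 11. Phenol 4 has two equivalent nucleophilic positions, each ortho to one hydroxyl and para to the other, so the alkylation has no regiochemical choice. The iodine already marks the future C7a.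

**4 back to 1.** The C–I bond para to the acetyl group is cut. In the dimethyl ether 1 that position is the only ring C–H without an ortho neighbour, so sterically controlled C–H borylation (boronate 2) followed by iododeboronation gives 3, and ether cleavage gives 4. The acetyl group and both oxygens are bought in place.

**9 back to 5 and 7.** The pyranone is cut into a three-carbon diacyl unit 7 and the enol ether 6 of the symmetrical ketone 5. C-acylation gives acyl chloride 8, which lactonises.

## Alternatives that were turned down

**Alternative 1:** one-carbon boron linchpin.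
- Disconnection: C2–C3 and the bond from C2 to the alkene carbon. C2 is a single inserted carbon.
- Forward key step: Matteson homologation. The benzylic boronic ester A2, carrying a chiral diol, takes up dichloromethyllithium A3; the first 1,2-shift makes C2–C3. The alkenyl Grignard reagent A4 then adds to boron, and the second shift gives A1.
- What would follow: oxidation of C–B with retention, closure of ring B by displacement of an ortho fluoride, exchange of the other two fluorides for oxygen, acylation at C5, and pyranonylmethylation at C7.
- For: C2 is set by reagent control in a three-component step. The ring closure is an ordinary aromatic substitution. The last C–C bond is made at the only free position of an electron-rich acylphloroglucinol-type ring, which is closer to established reactivity than step 5 of the chosen route.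
- Against: A1 is an allylic boronic ester, and a 1,3-shift of boron would erase the stereocentre. Replacing two aryl fluorides by oxygen on a ring that becomes more electron-rich with each exchange is slow. The diene and the allylic ether would have to survive organolithium and hot alkoxide steps. Some seven steps follow the key step.
- Comparison: the chosen route buys the oxygen and acetyl pattern, takes C2 from the chiral pool with no stereoselective step, and needs one step after the key step. In exchange it accepts a harder arene alkylation in step 5 and a hindered palladium step.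

**Alternative 2:** benzene ring last.
- Disconnection: ring A at C4–C5.
- Forward key step: in the dihydrofuran A6, an ester sits on the future C3a and a 2,4-dioxopentyl arm on the future C7a. Base forms the carbanion between the two ketones, which attacks the ester in a Claisen condensation; enolisation aromatises the new ring to A5. The methide 11 would then alkylate C7.
- For: no phenol protection and no transition metal; the alkene is present throughout under mild base. Which oxygen becomes O1 is fixed by construction. The last alkylation is again at the only free, very nucleophilic position, which is stronger than the chosen route on that point.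
- Against: the key step sets no stereocentre, so an enantioenriched 2-alkenyl dihydrofuran must be made first. A6 is a triketo ester that can also close through oxygen to a pyranone. Its own synthesis is a linear sequence longer than the whole chosen route.
- Comparison: the risk is spread over making A6 and steering its cyclisation. The chosen route concentrates the risk in one convergent step between two fragments built by routine chemistry.

**Alternative 3:** aryne takes acetyl and hydroxyl.
- Disconnection: C5–acetyl and C6–O.
- Forward key step: a fluoride source turns the silyl triflate A8 into the C5–C6 aryne. Acetic acid A9 adds with its oxygen at C6, the carbon remote from the C4 alkoxy group, and the acyl group moves to C5, giving A7. C7 alkylation and acetal removal would follow.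
- For: acetyl and hydroxyl are set together, with regiochemistry dictated by the C4 substituent. The conditions are room temperature and metal-free, milder than the chosen key step. C7 is again the only free position.
- Against: simple O–H addition to the aryne, giving an aryl acetate, competes with acyl transfer, especially for a small acidic partner. A8 is a late intermediate that already holds the stereocentre and the diene. Its triflate is made from the C6 phenol, so that oxygen is removed and put back. C2 is not addressed by the key step.
- Comparison: the chosen route never has to create the acetyl/oxygen pattern and is shorter and convergent. Alternative 3 is gentler at the key step and surer in its last C–C bond.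

Key step: step 11

## Route

**Step 1**
Reactants: 1 1-(2,6-dimethoxyphenyl)ethanone
Product: 3 1-(4-iodo-2,6-dimethoxyphenyl)ethanone, via pinacol arylboronate 2 (not isolated)
Conditions: [Ir(OMe)(cod)]2 (1.5 mol%), dtbpy (3 mol%), B2pin2, THF, 80 °C; evaporate; CuI (10 mol%), 1,10-phenanthroline (20 mol%), KI, MeOH/H2O, air, 80 °C
Reagents that add atoms: potassium iodide, [K+].[I-]; bis(pinacolato)diboron, CC1(C)OB(OC1(C)C)B1OC(C)(C)C(C)(C)O1 (its boron stays only in 2)
Why: Iridium-catalysed C–H borylation is governed by sterics and should take the only ring hydrogen without an ortho neighbour, C4 para to the acetyl group; copper-catalysed iododeboronation then puts iodine on the same carbon.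

**Step 2**
Reactants: 3 1-(4-iodo-2,6-dimethoxyphenyl)ethanone
Product: 4 1-(2,6-dihydroxy-4-iodophenyl)ethanone
Conditions: BBr3, CH2Cl2, −78 °C to rt; H2O
Reagents that add atoms: none
Why: Lewis-acid cleavage of aryl methyl ethers, assisted by chelation to the ortho carbonyl; the aryl iodide and the ketone are inert to BBr3.

**Step 3**
Reactants: 5 pentan-3-one
Product: 6 trimethyl(pent-2-en-3-yloxy)silane (E/Z mixture)
Conditions: Me3SiOTf, Et3N, CH2Cl2, 0 °C
Reagents that add atoms: trimethylsilyl trifluoromethanesulfonate, C[Si](C)(C)OS(=O)(=O)C(F)(F)F
Why: Soft enolisation and O-silylation of a ketone; the ketone is symmetrical, so only one constitutional isomer can form, and its geometry is lost in step 4.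

**Step 4**
Reactants: 6 trimethyl(pent-2-en-3-yloxy)silane; 7 propanedioyl dichloride
Product: 9 6-ethyl-4-hydroxy-5-methylpyran-2-one, via diketo acyl chloride 8 (not isolated)
Conditions: Et2O, −78 °C to rt
Reagents that add atoms: none
Why: C-acylation of the silyl enol ether by one acyl chloride gives 8, whose enol oxygen closes onto the second acyl chloride; this is the established pyranone synthesis from silyl enol ethers and malonyl dichloride.

**Step 5**
Reactants: 9 6-ethyl-4-hydroxy-5-methylpyran-2-one; 4 1-(2,6-dihydroxy-4-iodophenyl)ethanone
Product: 12 3-[(3-acetyl-2,4-dihydroxy-6-iodophenyl)methyl]-6-ethyl-4-hydroxy-5-methylpyran-2-one, via Mannich base 10 (not isolated), via pyranone methide 11 (not isolated)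
Conditions: [Me2N=CH2]I (1.0 equiv), MeCN, rt; then 4 (1.5 equiv), Et3N, 80 °C
Reagents that add atoms: N,N-dimethylmethylideneammonium iodide, C[N+](C)=C.[I-]
Why: A Mannich reaction at C3 of the pyranone gives 10, which on warming loses dimethylamine to the methide 11, a Michael acceptor; the phenoxide of 4 attacks it through the carbon ortho to one hydroxyl and para to the other, and adducts through oxygen revert. The two such carbons of 4 are equivalent, so one monoalkylation product is possible, and the excess of 4 holds back a second alkylation.

**Step 6**
Reactants: 12 3-[(3-acetyl-2,4-dihydroxy-6-iodophenyl)methyl]-6-ethyl-4-hydroxy-5-methylpyran-2-one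
Product: 13 3-{[3-acetyl-6-iodo-2,4-bis(methoxymethoxy)phenyl]methyl}-6-ethyl-4-(methoxymethoxy)-5-methylpyran-2-one
Conditions: NaH (3.3 equiv), DMF, 0 °C; MeOCH2Cl, 0 °C to rt
Reagents that add atoms: chloromethyl methyl ether, COCCl
Why: Williamson-type O-alkylation of the three acidic hydroxyls; the hard electrophile should take the C4 oxygen of the pyranone anion, not C3 or the lactone oxygen, and the limited amount of base leaves the methyl ketone un-enolised.

**Step 7**
Reactants: 14 methyl (2R)-oxirane-2-carboxylate
Product: 15 (2R)-N-methoxy-N-methyloxirane-2-carboxamide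
Conditions: MeNH(OMe)·HCl, iPrMgCl, THF, −20 °C
Reagents that add atoms: N,O-dimethylhydroxylamine hydrochloride, CNOC.Cl
Why: Aminolysis of the ester by the chloromagnesium amide gives the Weinreb amide; at −20 °C addition to the carbonyl should outrun opening of the epoxide, and the stereocentre is not involved.

**Step 8**
Reactants: 16 5-bromo-2-methylpent-2-ene; 15 (2R)-N-methoxy-N-methyloxirane-2-carboxamide
Product: 18 5-methyl-1-[(2R)-oxiran-2-yl]hex-4-en-1-one, via homoprenyl Grignard reagent 17 (not isolated)
Conditions: Mg, THF, rt; then 15, THF, −78 to 0 °C; aq. NH4Cl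
Reagents that add atoms: none
Why: Weinreb ketone synthesis: the chelated tetrahedral adduct prevents a second addition, and an uncatalysed Grignard reagent does not open the epoxide at this temperature; the ring strain of the epoxide makes its α-hydrogen too weakly acidic for epimerisation.

**Step 9**
Reactants: 18 5-methyl-1-[(2R)-oxiran-2-yl]hex-4-en-1-one
Product: 19 6-methyl-2-[(2R)-oxiran-2-yl]-1-(trimethylsilyl)hept-5-en-2-ol
Conditions: Me3SiCH2MgCl, THF, −78 to −20 °C; aq. NH4Cl at −20 °C
Reagents that add atoms: (trimethylsilyl)methylmagnesium chloride, C[Si](C)(C)C[Mg]Cl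
Why: 1,2-Addition of the Peterson reagent to the activated ketone; magnesium alkoxides of β-hydroxysilanes do not eliminate, and the cold quench should prevent a Payne rearrangement. The new carbinol centre is uncontrolled, which is harmless because it is destroyed in step 12.

**Step 10**
Reactants: 19 6-methyl-2-[(2R)-oxiran-2-yl]-1-(trimethylsilyl)hept-5-en-2-ol
Product: 20 {2-(methoxymethoxy)-6-methyl-2-[(2R)-oxiran-2-yl]hept-5-en-1-yl}trimethylsilane
Conditions: MeOCH2Cl, i-Pr2NEt, Bu4NI (cat.), CH2Cl2, 0 to 40 °C
Reagents that add atoms: chloromethyl methyl ether, COCCl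
Why: Acetalisation of a tertiary alcohol under amine buffering, with iodide catalysis to shorten the reaction; the buffered medium keeps the epoxide closed and the acid-labile β-hydroxysilane intact.

**Step 11**
Reactants: 13 3-{[3-acetyl-6-iodo-2,4-bis(methoxymethoxy)phenyl]methyl}-6-ethyl-4-(methoxymethoxy)-5-methylpyran-2-one; 20 {2-(methoxymethoxy)-6-methyl-2-[(2R)-oxiran-2-yl]hept-5-en-1-yl}trimethylsilane
Product: 21 1-[(2R)-7-{[6-ethyl-4-(methoxymethoxy)-5-methyl-2-oxopyran-3-yl]methyl}-4,6-bis(methoxymethoxy)-2-[2-(methoxymethoxy)-6-methyl-1-(trimethylsilyl)hept-5-en-2-yl]-2,3-dihydro-1-benzofuran-5-yl]ethanone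
Conditions: Pd(OAc)2 (10 mol%), XPhos (20 mol%), potassium 5-norbornene-2-carboxylate (50 mol%), K2CO3 (2 equiv), 20 (1.5 equiv), NMP, 70 °C, Ar
Reagents that add atoms: none
Why: Zerovalent palladium should insert into the C7a–I bond of 13, the strained alkene of the norbornene carboxylate then inserts, and carbonate-assisted palladation of the only ortho hydrogen (C3a–H) gives a five-membered aryl–norbornyl palladacycle. This divalent palladacycle opens the epoxide of 20 at its CH2 carbon in an SN2 sense, giving a tetravalent palladium alkyl from which reductive elimination forms C3a–C3; with both ortho positions filled, β-carbon elimination expels the norbornene. The side-chain alkoxide then binds the divalent arylpalladium, and C(aryl)–O reductive elimination from this six-membered palladacycle (Pd, C7a, C3a, C3, C2, O) closes ring B as a five-membered ring by forming C7a–O1. The closest known reaction type is the Catellani ortho-alkylation with ipso termination, in the form of the palladium/norbornene annulation of ortho-substituted aryl iodides with terminal epoxides to 2,3-dihydrobenzofurans. No stereocentre is formed: C2 is the epoxide carbon of 20, whose C–O bond is never broken, so the R configuration bought with 14 is carried over. The step needs site selectivity (C3a before the ipso carbon), which the relay enforces; regioselectivity at the epoxide, which the fully substituted carbon next to C2 secures by leaving only the CH2 end open; and a single alkylation, which the pyranonylmethyl group on C7 guarantees. The alkene is carried as a β-silyl acetal so that no vinyl epoxide meets zerovalent palladium and no acidic hydrogen sits on C2, and the acetal, unlike a silyl ether, cannot migrate to the neighbouring alkoxide before the C–O bond forms.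

**Step 12**
Reactants: 21 1-[(2R)-7-{[6-ethyl-4-(methoxymethoxy)-5-methyl-2-oxopyran-3-yl]methyl}-4,6-bis(methoxymethoxy)-2-[2-(methoxymethoxy)-6-methyl-1-(trimethylsilyl)hept-5-en-2-yl]-2,3-dihydro-1-benzofuran-5-yl]ethanone
Product: 22 1-[(2R)-7-[(6-ethyl-4-hydroxy-5-methyl-2-oxopyran-3-yl)methyl]-4,6-dihydroxy-2-(6-methylhepta-1,5-dien-2-yl)-2,3-dihydro-1-benzofuran-5-yl]ethanone
Conditions: HCl (1 M in MeOH, from AcCl), MeOH/THF, 0 to 40 °C
Reagents that add atoms: none
Why: Acid ionises the tertiary acetal, and the β-silyl cation loses silicon in an acid-mode Peterson elimination, which can only give the 1,1-disubstituted alkene; the same medium solvolyses the three methoxymethyl ethers. O1 is para to the acetyl group and therefore weakly basic, so the allylic C2–O1 bond and the configuration at C2 should survive.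

## Compound list

1 | 1-(2,6-dimethoxyphenyl)ethanone | CC(=O)c1c(OC)cccc1OC | starting material
2 | 1-[2,6-dimethoxy-4-(4,4,5,5-tetramethyl-1,3,2-dioxaborolan-2-yl)phenyl]ethanone | CC(=O)c1c(OC)cc(cc1OC)B1OC(C)(C)C(C)(C)O1 | intermediate (not isolated)
3 | 1-(4-iodo-2,6-dimethoxyphenyl)ethanone | CC(=O)c1c(OC)cc(I)cc1OC | intermediate
4 | 1-(2,6-dihydroxy-4-iodophenyl)ethanone | CC(=O)c1c(O)cc(I)cc1O | intermediate
5 | pentan-3-one | CCC(=O)CC | starting material
6 | trimethyl(pent-2-en-3-yloxy)silane (E/Z mixture) | CC=C(CC)O[Si](C)(C)C | intermediate
7 | propanedioyl dichloride | O=C(Cl)CC(=O)Cl | starting material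
8 | 4-methyl-3,5-dioxoheptanoyl chloride | CCC(=O)C(C)C(=O)CC(=O)Cl | intermediate (not isolated)
9 | 6-ethyl-4-hydroxy-5-methylpyran-2-one | CCc1oc(=O)cc(O)c1C | intermediate
10 | 3-[(dimethylamino)methyl]-6-ethyl-4-hydroxy-5-methylpyran-2-one | CCc1oc(=O)c(CN(C)C)c(O)c1C | intermediate (not isolated)
11 | 6-ethyl-5-methyl-3-methylidenepyran-2,4-dione | C=C1C(=O)OC(CC)=C(C)C1=O | intermediate (not isolated)
12 | 3-[(3-acetyl-2,4-dihydroxy-6-iodophenyl)methyl]-6-ethyl-4-hydroxy-5-methylpyran-2-one | CC(=O)c1c(O)cc(I)c(Cc2c(O)c(C)c(CC)oc2=O)c1O | intermediate
13 | 3-{[3-acetyl-6-iodo-2,4-bis(methoxymethoxy)phenyl]methyl}-6-ethyl-4-(methoxymethoxy)-5-methylpyran-2-one | CC(=O)c1c(OCOC)cc(I)c(Cc2c(OCOC)c(C)c(CC)oc2=O)c1OCOC | intermediate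
14 | methyl (2R)-oxirane-2-carboxylate | COC(=O)[C@H]1CO1 | starting material
15 | (2R)-N-methoxy-N-methyloxirane-2-carboxamide | CON(C)C(=O)[C@H]1CO1 | intermediate
16 | 5-bromo-2-methylpent-2-ene | CC(C)=CCCBr | starting material
17 | bromo(4-methylpent-3-en-1-yl)magnesium | CC(C)=CCC[Mg]Br | intermediate (not isolated)
18 | 5-methyl-1-[(2R)-oxiran-2-yl]hex-4-en-1-one | CC(C)=CCCC(=O)[C@H]1CO1 | intermediate
19 | 6-methyl-2-[(2R)-oxiran-2-yl]-1-(trimethylsilyl)hept-5-en-2-ol (both epimers at the carbinol carbon) | C[Si](C)(C)CC(O)(CCC=C(C)C)[C@H]1CO1 | intermediate
20 | {2-(methoxymethoxy)-6-methyl-2-[(2R)-oxiran-2-yl]hept-5-en-1-yl}trimethylsilane (both epimers at the acetal-bearing carbon) | C[Si](C)(C)CC(OCOC)(CCC=C(C)C)[C@H]1CO1 | intermediate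
21 | 1-[(2R)-7-{[6-ethyl-4-(methoxymethoxy)-5-methyl-2-oxopyran-3-yl]methyl}-4,6-bis(methoxymethoxy)-2-[2-(methoxymethoxy)-6-methyl-1-(trimethylsilyl)hept-5-en-2-yl]-2,3-dihydro-1-benzofuran-5-yl]ethanone | C[Si](C)(C)CC(OCOC)(CCC=C(C)C)[C@H]1Cc2c(OCOC)c(C(C)=O)c(OCOC)c(Cc3c(OCOC)c(C)c(CC)oc3=O)c2O1 | intermediate
22 | 1-[(2R)-7-[(6-ethyl-4-hydroxy-5-methyl-2-oxopyran-3-yl)methyl]-4,6-dihydroxy-2-(6-methylhepta-1,5-dien-2-yl)-2,3-dihydro-1-benzofuran-5-yl]ethanone | C=C(CCC=C(C)C)[C@H]1Cc2c(O)c(C(C)=O)c(O)c(Cc3c(O)c(C)c(CC)oc3=O)c2O1 | target

## Step count and least certain steps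

Total: 12 steps. Longest linear sequence: 6 steps (from 1 through steps 1, 2, 5, 6, 11, 12; the sequences from 5 and from 14 are equally long).

**Step 11 (key step).**
- Risk: palladation of C3a–H, which is flanked by the C4 acetal, or attack of the palladacycle on the hindered epoxide may be too slow, so that the arylpalladium is consumed by ipso reduction or by products that retain the norbornene. Slow C–O reductive elimination would let the palladium alkoxide undergo β-hydride elimination to a ketone. Iodide may also strip the vinylogous acetal from the pyranone oxygen.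
- Fallback, from 13 back to the route at 22: Miyaura borylation of 13 (Pd(dppf)Cl2, B2pin2, KOAc, dioxane) gives the boronate 3-{[3-acetyl-2,4-bis(methoxymethoxy)-6-(4,4,5,5-tetramethyl-1,3,2-dioxaborolan-2-yl)phenyl]methyl}-6-ethyl-4-(methoxymethoxy)-5-methylpyran-2-one F1. It is oxidised in the same flask (NaBO3·4H2O, THF/H2O) to the phenol 3-{[3-acetyl-6-hydroxy-2,4-bis(methoxymethoxy)phenyl]methyl}-6-ethyl-4-(methoxymethoxy)-5-methylpyran-2-one F2. N-Iodosuccinimide iodinates the only ring hydrogen, giving the ortho-iodophenol 3-{[3-acetyl-6-hydroxy-5-iodo-2,4-bis(methoxymethoxy)phenyl]methyl}-6-ethyl-4-(methoxymethoxy)-5-methylpyran-2-one F3. An enantioselective Heck/Tsuji–Trost heteroannulation with commercial 7-methyl-3-methylideneocta-1,6-diene (C=CC(=C)CCC=C(C)C; Pd2(dba)3, a chiral monophosphine ligand, K2CO3) follows: the arylpalladium adds to the vinyl terminus of the diene and the phenoxide closes on the π-allyl at C2. This gives 1-[(2R)-7-{[6-ethyl-4-(methoxymethoxy)-5-methyl-2-oxopyran-3-yl]methyl}-4,6-bis(methoxymethoxy)-2-(6-methylhepta-1,5-dien-2-yl)-2,3-dihydro-1-benzofuran-5-yl]ethanone F4, which the conditions of step 12 convert into 22. This path gives up chiral-pool control: C2 then depends on the ligand and on the regiochemistry of diene insertion.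

**Step 5.**
- Risk: carbon alkylation next to the iodine may be slow, so that the methide instead adds to unreacted pyranone (a methylene-bridged dimer) or alkylates the product a second time.
- Fallback, from 4 back to the route at 12 (polarity reversed): 4 is aminomethylated with the same iminium salt to 1-{3-[(dimethylamino)methyl]-2,6-dihydroxy-4-iodophenyl}ethanone F5. Heating F5 with 9 in dioxane expels dimethylamine and unmasks an electrophilic benzylic carbon, which the pyranone attacks through C3. The small iminium ion is the species that has to approach the hindered ring carbon, and the pyranone, the better carbon nucleophile, forms the final bond.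

**Step 10.**
- Risk: slow acetalisation of the hindered tertiary alcohol would give chloride time to open the epoxide, or adventitious acid time to trigger premature elimination of the β-hydroxysilane.
- Fallback, from 19 back to the route at 22: silylation at −78 °C (Et3SiOTf, 2,6-lutidine, CH2Cl2) gives triethyl{[6-methyl-2-[(2R)-oxiran-2-yl]-1-(trimethylsilyl)hept-5-en-2-yl]oxy}silane F6. Under the conditions of step 11 with 13 it gives 1-[(2R)-7-{[6-ethyl-4-(methoxymethoxy)-5-methyl-2-oxopyran-3-yl]methyl}-4,6-bis(methoxymethoxy)-2-[6-methyl-2-(triethylsilyloxy)-1-(trimethylsilyl)hept-5-en-2-yl]-2,3-dihydro-1-benzofuran-5-yl]ethanone F7, and the conditions of step 12 convert F7 into 22. The price is the possibility of silyl migration to the alkoxide during the key step.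

**Step 12.**
- Risk: while the slowest acetal is being cleaved, protic acid may add methanol or HCl across the alkenes or ionise the allylic C2–O1 bond. A hydride shift from C2 to the cationic carbon, competing with loss of silicon, would scramble C2.
- Fallback, from 21 directly to 22, leaving Brønsted solvolysis for a Lewis acid–thiol transacetalisation: ZnBr2 and propane-1-thiol in CH2Cl2 at 0 °C for minutes. The thiol captures each methoxymethyl cation, the tertiary acetal ionises with loss of silicon, and no free mineral acid is present.

**Step 7.**
- Risk: chloride or the magnesium amide may open the epoxide at CH2 in competition with attack at the ester carbonyl.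
- Fallback, from 14 back to the route at 15: saponification (KOH, EtOH, 0 °C) gives potassium (2R)-oxirane-2-carboxylate F8, which is coupled with N,O-dimethylhydroxylamine hydrochloride using a carbodiimide (EDC·HCl, CH2Cl2, 0 °C).

## Further compounds

F1 | step 11 | 3-{[3-acetyl-2,4-bis(methoxymethoxy)-6-(4,4,5,5-tetramethyl-1,3,2-dioxaborolan-2-yl)phenyl]methyl}-6-ethyl-4-(methoxymethoxy)-5-methylpyran-2-one | CC(=O)c1c(OCOC)cc(B2OC(C)(C)C(C)(C)O2)c(Cc2c(OCOC)c(C)c(CC)oc2=O)c1OCOC
F2 | step 11 | 3-{[3-acetyl-6-hydroxy-2,4-bis(methoxymethoxy)phenyl]methyl}-6-ethyl-4-(methoxymethoxy)-5-methylpyran-2-one | CC(=O)c1c(OCOC)cc(O)c(Cc2c(OCOC)c(C)c(CC)oc2=O)c1OCOC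
F3 | step 11 | 3-{[3-acetyl-6-hydroxy-5-iodo-2,4-bis(methoxymethoxy)phenyl]methyl}-6-ethyl-4-(methoxymethoxy)-5-methylpyran-2-one | CC(=O)c1c(OCOC)c(I)c(O)c(Cc2c(OCOC)c(C)c(CC)oc2=O)c1OCOC
F4 | step 11 | 1-[(2R)-7-{[6-ethyl-4-(methoxymethoxy)-5-methyl-2-oxopyran-3-yl]methyl}-4,6-bis(methoxymethoxy)-2-(6-methylhepta-1,5-dien-2-yl)-2,3-dihydro-1-benzofuran-5-yl]ethanone | C=C(CCC=C(C)C)[C@H]1Cc2c(OCOC)c(C(C)=O)c(OCOC)c(Cc3c(OCOC)c(C)c(CC)oc3=O)c2O1
F5 | step 5 | 1-{3-[(dimethylamino)methyl]-2,6-dihydroxy-4-iodophenyl}ethanone | CC(=O)c1c(O)cc(I)c(CN(C)C)c1O
F6 | step 10 | triethyl{[6-methyl-2-[(2R)-oxiran-2-yl]-1-(trimethylsilyl)hept-5-en-2-yl]oxy}silane | C[Si](C)(C)CC(O[Si](CC)(CC)CC)(CCC=C(C)C)[C@H]1CO1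
F7 | step 10 | 1-[(2R)-7-{[6-ethyl-4-(methoxymethoxy)-5-methyl-2-oxopyran-3-yl]methyl}-4,6-bis(methoxymethoxy)-2-[6-methyl-2-(triethylsilyloxy)-1-(trimethylsilyl)hept-5-en-2-yl]-2,3-dihydro-1-benzofuran-5-yl]ethanone | C[Si](C)(C)CC(O[Si](CC)(CC)CC)(CCC=C(C)C)[C@H]1Cc2c(OCOC)c(C(C)=O)c(OCOC)c(Cc3c(OCOC)c(C)c(CC)oc3=O)c2O1
F0 | step 12 | none | none
F8 | step 7 | potassium (2R)-oxirane-2-carboxylate | [K+].[O-]C(=O)[C@H]1CO1
A1 | alternative 1 | (4R,5R)-4,5-dicyclohexyl-2-[(2R)-7-methyl-3-methylidene-1-(2,4,6-trifluorophenyl)oct-6-en-2-yl]-1,3,2-dioxaborolane | C=C(CCC=C(C)C)[C@@H](Cc1c(F)cc(F)cc1F)B1O[C@H](C2CCCCC2)[C@@H](C2CCCCC2)O1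
A2 | alternative 1 | (4R,5R)-4,5-dicyclohexyl-2-[(2,4,6-trifluorophenyl)methyl]-1,3,2-dioxaborolane | Fc1cc(F)cc(F)c1CB1O[C@H](C2CCCCC2)[C@@H](C2CCCCC2)O1
A3 | alternative 1 | dichloromethyllithium | [Li]C(Cl)Cl
A4 | alternative 1 | bromo(6-methylhepta-1,5-dien-2-yl)magnesium | C=C(CCC=C(C)C)[Mg]Br
A5 | alternative 2 | 1-[(2R)-4,6-dihydroxy-2-(6-methylhepta-1,5-dien-2-yl)-2,3-dihydro-1-benzofuran-5-yl]ethanone | C=C(CCC=C(C)C)[C@H]1Cc2c(O)c(C(C)=O)c(O)cc2O1
A6 | alternative 2 | methyl (5R)-5-(6-methylhepta-1,5-dien-2-yl)-2-(2,4-dioxopentyl)-4,5-dihydrofuran-3-carboxylate | C=C(CCC=C(C)C)[C@H]1CC(C(=O)OC)=C(CC(=O)CC(C)=O)O1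
A7 | alternative 3 | 1-[(2R)-6-hydroxy-4-(methoxymethoxy)-2-(6-methylhepta-1,5-dien-2-yl)-2,3-dihydro-1-benzofuran-5-yl]ethanone | C=C(CCC=C(C)C)[C@H]1Cc2c(OCOC)c(C(C)=O)c(O)cc2O1
A8 | alternative 3 | (2R)-4-(methoxymethoxy)-2-(6-methylhepta-1,5-dien-2-yl)-5-(trimethylsilyl)-2,3-dihydro-1-benzofuran-6-yl trifluoromethanesulfonate | C=C(CCC=C(C)C)[C@H]1Cc2c(OCOC)c([Si](C)(C)C)c(OS(=O)(=O)C(F)(F)F)cc2O1
A9 | alternative 3 | acetic acid | CC(=O)O
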